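**Assumption:** compounds 6, 9, 10 and 13 are treated as catalogue items. If any is unavailable, it is one benzylation or bromination away from homovanillic acid, syringol or 4-bromoguaiacol.

## Retrosynthetic overview
1. The C7'–C1' bond is cut last. It is formed by light-driven Ni/photoredox deoxygenative coupling of alcohol 8 with aryl bromide 14, followed by global debenzylation.
2. For 14, C7''–C1'' comes from chelation-controlled ArMgBr addition to an (S)-2-aryloxypropanal. C8''–O comes from Mitsunobu inversion of methyl (R)-lactate.
3. For 8, C7–C8 comes from a new, invertive Ni/photoredox decarboxylative benzylation of trans-β-lactone 5. The resulting acid is then reduced.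
4. Lactone 5 comes from ethyl (S)-3-hydroxybutanoate by anti-selective methylation, saponification and lactonisation.
5. All three arenes are purchased. The only ring made is the transient oxetan-2-one 5, formed in step 3 and opened in step 4.

## Route

**Step 1**
Reactants: 1 ethyl (S)-3-hydroxybutanoate; 2 iodomethane
Product: 3 ethyl (2S,3S)-3-hydroxy-2-methylbutanoate (anti)
Conditions: LDA (2.2 equiv), THF, −78 → −20 °C; MeI, DMPU, −78 → 0 °C
Reagents that add atoms: iodomethane, CI
Why: Fráter–Seebach alkylation, in which the Li-chelated alkoxide–enolate dianion is methylated anti to the C3 methyl, so the purchased centre sets C2 (future C8') with typically ≥95:5 anti selectivity.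

**Step 2**
Reactants: 3
Product: 4 (2S,3S)-3-hydroxy-2-methylbutanoic acid
Conditions: LiOH·H2O, THF/H2O, 0 °C → rt; KHSO4 work-up
Reagents that add atoms: water/hydroxide, O
Why: Plain ester saponification, where the carboxylate formed resists enolisation and neither stereocentre is touched.

**Step 3**
Reactants: 4
Product: 5 (3S,4S)-3,4-dimethyloxetan-2-one (trans-β-lactone)
Conditions: PhSO2Cl (2 equiv), pyridine, 0–4 °C, 18 h
Reagents that add atoms: none
Why: Adam-type β-lactonisation by carboxyl activation closes the ring through the hydroxyl oxygen, so both centres are retained and the anti acid gives the trans lactone.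

**Step 4 (key step, new)**
Reactants: 5; 6 2-[4-(benzyloxy)-3-methoxyphenyl]acetic acid (2 equiv)
Product: 7 (2S,3S)-4-[4-(benzyloxy)-3-methoxyphenyl]-2,3-dimethylbutanoic acid
Conditions: Ni(cod)2 (10 mol %), 4,4'-(MeO)2-bpy (12 mol %), Ir[dF(CF3)ppy]2(dtbbpy)PF6 (2 mol %), Cs2CO3 (0.25 equiv), halide-free MeCN, 450 nm LEDs, 25 °C; acidic work-up
Reagents that add atoms: none (the ArCH2 unit comes from 6; CO2 is lost)
Why: Proposed new method: excited Ir oxidises the arylacetate of 6 to a benzylic radical with loss of CO2, while (bpy)Ni(0) attacks C4 of the strained lactone in SN2 fashion (alkyl–O oxidative addition, inversion) to give a five-membered nickelalactone; radical capture gives Ni(III), retentive C(sp3)–C(sp3) reductive elimination forms C7–C8 with net inversion (setting 8S and the erythro dimethyl pair), Ir(II) returns Ni(I) to Ni(0), and proton exchange with the more acidic 6 keeps the base catalytic and leaves 7 as the non-oxidisable free acid; halide is excluded to prevent a stereorandom β-halo-acid radical pathway; the closest known reaction types are decarboxylative metallaphotoredox sp3–sp3 coupling of acids with alkyl halides, stoichiometric Ni(0) alkyl–O insertion into β-lactones and invertive insertion into aziridines, and SN2 opening of β-lactones by organocuprates.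

**Step 5**
Reactants: 7
Product: 8 (2S,3S)-4-[4-(benzyloxy)-3-methoxyphenyl]-2,3-dimethylbutan-1-ol
Conditions: BH3·THF (2 equiv), THF, 0 °C → rt
Reagents that add atoms: none
Why: Chemoselective borane reduction of the acid via acyloxyborane proceeds without enolisation, so C2 is preserved and the benzyl ether is inert.

**Step 6**
Reactants: 9 4-bromo-2,6-dimethoxyphenol; 10 methyl (R)-lactate
Product: 11 methyl (S)-2-(4-bromo-2,6-dimethoxyphenoxy)propanoate
Conditions: PPh3, DIAD, THF, 0 °C → rt
Reagents that add atoms: none
Why: Mitsunobu etherification is a clean SN2 displacement, so the purchased (R)-carbinol is inverted to the (S)-aryl ether (C8'').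

**Step 7**
Reactants: 11
Product: 12 (S)-2-(4-bromo-2,6-dimethoxyphenoxy)propanal
Conditions: DIBAL-H (1.1 equiv), CH2Cl2, −78 °C; Rochelle salt; used crude at once
Reagents that add atoms: none
Why: Partial ester reduction stops at the tetrahedral aluminium hemiacetal at −78 °C, and using the crude aldehyde immediately avoids α-epimerisation; ArBr is untouched.

**Step 8**
Reactants: 12; 13 1-(benzyloxy)-4-bromo-2-methoxybenzene (as its Grignard reagent)
Product: 14 (1S,2S)-1-[4-(benzyloxy)-3-methoxyphenyl]-2-(4-bromo-2,6-dimethoxyphenoxy)propan-1-ol (threo)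
Conditions: 13, Mg, THF → ArMgBr (1.5 equiv); 12 pre-complexed with MgBr2·OEt2 (2.5 equiv), CH2Cl2, −78 → −40 °C; the minor erythro isomer is removed by chromatography
Reagents that add atoms: none (the aryl group comes from 13)
Why: Cram-chelate Grignard addition, in which Mg bridges C=O and the twisted, o-OMe-assisted aryloxy oxygen and the aryl group attacks anti to the methyl, so C8'' sets C7'' as syn/threo (S,S); ArMgBr does not exchange with the ArBr at this temperature.

**Step 9 (key fragment union)**
Reactants: 8; 14
Product: 15 4,4''-di-O-benzyl ether of the target (7''S,8S,8'R,8''S)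
Conditions: 8 (1.4 equiv), 5,7-di-tert-butyl-3-phenylbenzoxazolium BF4 (1.3 equiv), pyridine, MTBE, rt, 15 min; then 14 (1.0 equiv), Ir(ppy)2(dtbbpy)PF6 (1.5 mol %), NiBr2·dtbbpy (5 mol %), quinuclidine (1.75 equiv), DMA, 450 nm LEDs, rt
Reagents that add atoms: none
Why: NHC-mediated metallaphotoredox deoxygenative arylation, in which the pre-formed alcohol adduct is photo-oxidised and β-scission releases the primary C7' radical (C8' is β to it and is not scrambled) for Ni-catalysed coupling with the unhindered ArBr; the azolium salt is limiting, so the free 7''-OH is never activated.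

**Step 10**
Reactants: 15
Product: 16 target, (+)-(7''S,8S,8'R,8''S)-4,4''-dihydroxy-3,3',3'',5'-tetramethoxy-4',8''-oxy-8,8'-sesquineolignan-7''-ol
Conditions: H2 (1 atm), 10 % Pd/C, EtOAc/EtOH (neutral), rt, stopped after 2 equiv uptake
Reagents that add atoms: none
Why: Hydrogenolysis of the two primary benzyl aryl ethers is much faster than cleavage of the secondary 7''-OH under neutral conditions, and no stereocentre is affected.

## Compound list
| No. | Name | SMILES | Role |
|---|---|---|---|
| 1 | ethyl (S)-3-hydroxybutanoate | `CCOC(=O)C[C@H](C)O` | starting material |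
| 2 | iodomethane | `CI` | starting material |
| 3 | ethyl (2S,3S)-3-hydroxy-2-methylbutanoate | `CCOC(=O)[C@@H](C)[C@H](C)O` | intermediate |
| 4 | (2S,3S)-3-hydroxy-2-methylbutanoic acid | `OC(=O)[C@@H](C)[C@H](C)O` | intermediate |
| 5 | (3S,4S)-3,4-dimethyloxetan-2-one | `C[C@@H]1OC(=O)[C@H]1C` | intermediate |
| 6 | 2-[4-(benzyloxy)-3-methoxyphenyl]acetic acid | `COc1cc(CC(=O)O)ccc1OCc1ccccc1` | starting material |
| 7 | (2S,3S)-4-[4-(benzyloxy)-3-methoxyphenyl]-2,3-dimethylbutanoic acid | `COc1cc(C[C@H](C)[C@H](C)C(=O)O)ccc1OCc1ccccc1` | intermediate |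
| 8 | (2S,3S)-4-[4-(benzyloxy)-3-methoxyphenyl]-2,3-dimethylbutan-1-ol | `COc1cc(C[C@H](C)[C@H](C)CO)ccc1OCc1ccccc1` | intermediate |
| 9 | 4-bromo-2,6-dimethoxyphenol | `COc1cc(Br)cc(OC)c1O` | starting material |
| 10 | methyl (R)-lactate | `COC(=O)[C@@H](C)O` | starting material |
| 11 | methyl (S)-2-(4-bromo-2,6-dimethoxyphenoxy)propanoate | `COC(=O)[C@H](C)Oc1c(OC)cc(Br)cc1OC` | intermediate |
| 12 | (S)-2-(4-bromo-2,6-dimethoxyphenoxy)propanal | `O=C[C@H](C)Oc1c(OC)cc(Br)cc1OC` | intermediate |
| 13 | 1-(benzyloxy)-4-bromo-2-methoxybenzene | `COc1cc(Br)ccc1OCc1ccccc1` | starting material |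
| 14 | (1S,2S)-1-[4-(benzyloxy)-3-methoxyphenyl]-2-(4-bromo-2,6-dimethoxyphenoxy)propan-1-ol | `COc1cc(Br)cc(OC)c1O[C@@H](C)[C@@H](O)c1ccc(OCc2ccccc2)c(OC)c1` | intermediate |
| 15 | 4,4''-di-O-benzyl target | `COc1cc(C[C@H](C)[C@H](C)Cc2cc(OC)c(O[C@@H](C)[C@@H](O)c3ccc(OCc4ccccc4)c(OC)c3)c(OC)c2)ccc1OCc1ccccc1` | intermediate |
| 16 | target sesquineolignan | `COc1cc(C[C@H](C)[C@H](C)Cc2cc(OC)c(O[C@@H](C)[C@@H](O)c3ccc(O)c(OC)c3)c(OC)c2)ccc1O` | target |

## Step count
- Total steps: 10
- Longest linear sequence: 7 (steps 1–5, 9, 10)

## Three steps most likely to fail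
1. **Step 4 (new reaction).**
   - Risks:
     - Ni(0) insertion at the hindered secondary C–O may be slow.
     - The nickelalactone may undergo β-H elimination through the exocyclic methyl.
     - Ni–C homolysis could erode the inversion.
     - The benzyl radical may dimerise.
     - Carboxylate may open or oligomerise lactone 5.
   - Fallback (known chemistry): make 4-(benzyloxy)-3-methoxybenzylmagnesium chloride from the benzyl chloride. Add it to 5 with CuBr·SMe2 in THF/Me2S at −30 °C. This is the organocuprate SN2 alkyl–O opening of a β-lactone, with the same inversion, and it gives 7.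
2. **Step 8 (threo/erythro ratio).**
   - Risk: the aryloxy oxygen may chelate weakly, so Felkin–Anh addition to the erythro isomer competes.
   - Fallback: oxidise the diastereomer mixture with DMP to the (S)-α-aryloxy aryl ketone. Reduce it with L-Selectride at −78 °C, where non-chelated polar Felkin–Anh hydride delivery gives the threo alcohol 14.
3. **Step 9 (fragment union).**
   - Risks: the electron-rich ArBr may be sluggish, and an excess of the valuable alcohol is needed. The 4-arylbutyl radical could also cyclise onto ring A.
   - Fallback: switch to polar Pd chemistry. Carry out Appel iodination of 8, then Zn/LiCl insertion to the alkylzinc iodide. Couple this under Pd/CPhos Negishi conditions with the TES ether of 14, and remove the TES group on mild acidic work-up before step 10.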